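(The readings are calculated for an exercise.)

1. The vessel is closed and stirred, so whatever leaves X and Z stands as Q or G. I read the product at the last reading of a run as charge minus X minus Z.

| setting | blue | green | flask |
|---|---|---|---|
| X | 1.1 M | 1.1 M | 1.1 M |
| Z | 1.1 M | 1.1 M | 1.1 M |
| E | 0.82 M | 1.65 M | 1.65 M |
| D | 55 mM | 28 mM | 55 mM |
| remark | run made earlier | run made earlier |  |
| time |  |  | 3.0 d |

- blue (time / h: X / %, Z / %, Q / %): 3.00: 48.0, 49.1, 1.7; 5.00: 45.7, 46.8, 3.8; 8.00: 43.5, 45.5, 8.2; 12.0: 40.7, 42.4, 11.1; 20.0: 39.3, 40.2, 14.5; 30.0: 38.3, 39.1, 15.5; 40.0: 38.3, 39.1, 15.5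
- green (time / h: X / %, Z / %, Q / %): 4.00: 47.0, 48.1, 3.7; 10.0: 40.4, 43.3, 11.0; 20.0: 35.1, 37.1, 19.1; 30.0: 33.5, 34.1, 20.6; 40.0: 33.3, 33.4, 23.3

(scatter of a reading: 0.5 percentage points)

- part of the X and Z charged together that has reacted at 3.0 d
- excess of Q over G in the product at 3.0 d
- excess of Z over X among what is left of the two at 3.0 d

- L is single-handed; X and Z are mirror images of each other, charged as a racemate, each of them at the stated concentration
- the numbers in the tables scatter by 0.5 percentage points (one standard deviation)
- an excess is the difference of the two amounts in percent of their sum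
- an excess is below zero if the other one leads

2. The blue run ends with 0.497 M of product from 0.82 M of E. The green run ends with 0.733 M from 1.65 M.

3. I follow one molecule of E to a fork, which is my assumption. It meets L and a substrate and becomes product, or it is lost on its own. I take both branches as first order in [E], so [E] cancels from the odds. At fixed [X] and [Z] I let the first branch scale with catalyst and the second not.

4. I count E charged minus product as lost, which treats the last reading as the end of E. So I divide product made by E lost, then by [D] charged. Blue gives 28.0 M⁻¹ and green gives 28.5 M⁻¹, as readings, although [E] and [D] differ between the runs. I carry their mean, 28.3 M⁻¹: the E split, the odds of product against loss for one molecule of E per [D] charged, a branching ratio, with [X] and [Z] charged as here.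

5. For the flask I reckon odds of 1.55, so a molecule of E has an estimated chance of 60.9% of becoming product. My reckoning gives c of 45.6%.

6. The forecast says c 44%, eP 37%, eS 1%. It reasons that “the catalyst dies with time”; my reckoning instead loses E.

7. The flask gives c 45.1%, eP 31.6%, eS 0.0232%. The forecast's c and eS lie within the tolerance, and its eP stands 5.4 percentage points too high.

    E + L + X → L + Q (k = 1.29 M⁻² h⁻¹)
    E + L + Z → L + G (k = 0.624 M⁻² h⁻¹)
    D → L (k = 0.227 h⁻¹)
    X ⇌ Z (k = 0.0891 h⁻¹)
    E → J (k = 0.0388 h⁻¹)

8. In the flask E, the limiting reagent, stands at 0.0584% of its charge at 3.00 d. At that time E turns into J at 0.91 of the rate at which E + L + X gives L + Q. The flask's product over J gives odds of 1.51, against my 1.55.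

9. A neighbour flask holds 0.093 M of D, with its other charges and its time as in the flask. The E split gives it odds of 2.63, so c should be 54.3%. It computes to 51.6%.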